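(All runs are simulated on assumed constants, and the scatter is random.)

Partner is what I count first in the south-west flask, the one asked about and followed so far.

in all of them: solid substrate 0.50 M
- south-west: partner 1 M; the very flask that is asked about, followed so far
- north-west: partner 2 M; run made earlier
- flask: partner 1.00 M; time 2.0 d

south-west run (percent of the solid substrate charged)

| time / h | target / % | solid substrate / % |
|---|---|---|
| 3.00 | 54.1 | 1.0 |
| 10.0 | 55.2 | 0 |
| 20.0 | 53.2 | 0 |
| 30.0 | 56.3 | 0 |
| 40.0 | 54.8 | 0.5 |

north-west run (percent of the solid substrate charged)

| time / min | target / % | solid substrate / % |
|---|---|---|
| 8.00 | 23.8 | 54.8 |
| 15.0 | 42.7 | 16.4 |
| 30.0 | 54.7 | 0 |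
| 60.0 | 55.5 | 1.1 |
| 120 | 55.2 | 0.2 |

(scatter of a reading: 1 percentage point)

- percent here means solid substrate units held: one side product counts as two
- solid substrate is a solid; its amount is given per volume of the solution
- target taken out counts as made
- the analysis behind the earlier runs scatters by 1 percentage point, standard deviation
- steps thought possible: solid substrate <-> dissolved substrate; dissolved substrate + partner -> target; solid substrate + target -> side product
- at the start none of the solid substrate is in solution
- additions bring no volume worth counting

- blue: at 2.0 d add partner, 50.0 % of the amount charged, then wait 4.0 d
- ochre: at 2.0 d take out 90 % of the target then present, then wait 4.0 d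
- green: change nothing and wait 4.0 d more

1. target, in percent of the solid substrate first charged, at 2.0 d
2. what to do for the largest gain in target; "none" if nothing gains more than 2 percentage points (blue / ochre / green / none)
3. target present, with what was taken out counted in, in percent of the solid substrate first charged, after ochre
4. target present, with what was taken out counted in, in percent of the solid substrate first charged, after green

The target readings of that flask average

Y = 54.7 %

I count the remainder as side product. One side product holds two units and used up one target, so the share of the charge ever made into target is

M = (1 + Y)/2 = 77.4 %

Each target made took one partner. With c_B the partner charged and c_S the solid substrate charged,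

D = c_B/(M c_S) = 2.59

This cover number D is the partner charged over the partner that the target made requires. It stands above 1, so I take solid substrate as the limiting reagent and expect nothing from blue.

Is one number enough? No. The target readings of the north-west run from 30.0 min on average 55.1 %, although the same reckoning gives that run a cover of 5.16, twice as much. So in these two runs D says which charge ends first, not how much target stands. For ochre and green I need a second fact: the listed loss of target takes solid, and the south-west solid reads 0 % at 10.0 h and 0.5 % at 40.0 h, within the scatter of 1 percentage point. I commit to Y at 2.0 d and no useful option.

The forecast gives 55 %, none, 55 % and 55 %, on the ground that “No listed step consumes target once the solid has gone.”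

The south-west flask gives 54.5 %, best none, with gains of 0 points, 0 points and 0 points.

    solid substrate ⇌ dissolved substrate, rate k1*(cs1 - [dissolved substrate]) while solid is left; crystals form when [dissolved substrate] > cs1 (solubility = 0.160 M, k = 0.140 /min)
    dissolved substrate + partner → target (k = 1.60 /M/min)
    solid substrate + target → side product (k = 0.310 /M/min)

The forecast stands, but a moved charge can undo it: at 0.564 M of solid substrate the answer has shifted by 5 points. The cover predicts 61.3 % of the partner left, and the flask holds 61.4 % at 48.0 h.

With 2.0 M of solid substrate and M kept, D becomes 0.646, below 1, so partner should run short. The computed flask has partner 0 %, dissolved substrate 6.87 %, target 6.87 % and side product 86.3 %.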